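Ring A is closed last through the C1–C10 bond: the cross-conjugated enolate of a monocyclic, carvone-derived ring B enone (C9 ketone, C10 its α′ carbon) displaces a primary iodide at C1 of a C(CH3)2CH2CH2CH2I chain carried by C5. This single alkylation forms ring A and the quaternary C10; because the tether sits on the neighbouring C5, C1 must bond syn to C4, so the (S)-carvone stereocentre at C5 dictates C10. C5 is afterwards inverted by equilibration next to a C6 ketone, which also sets up the C7 hydroxylation and the 6β-acetate; the side chain is completed by B-alkyl Suzuki coupling.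

Key step: step 5

Remark: labdane numbering is used throughout (ring A = C1–C5 and C10; ring B = C5–C10; C17 = methyl on C8; C11–C16 = side chain; α = face of H5 in the target, β = face of the C10 methyl); the C9 carbinol configuration in 10–12 is drawn as expected from convex-face attack but is of no consequence, since C9 becomes sp2 in step 8.

Step 1
Reactants: 1 (S)-(+)-carvone
Product: 3 (5S,6R)-2,6-dimethyl-5-(prop-1-en-2-yl)cyclohex-2-en-1-one (trans-6-methylcarvone), via lithium enolate 2 (not isolated)
Conditions: LiN(iPr)2, THF, −78 °C; then MeI, −78 → 0 °C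
Reagents that add atoms: iodomethane CI
Why: Kinetic deprotonation at the α′ carbon (future C10) and C-methylation anti to the neighbouring isopropenyl group (kinetic enolate alkylation) should give mainly the trans isomer; this centre is re-enolised in step 5, so its configuration does not matter.

Step 2
Reactants: 3 trans-6-methylcarvone; 4 acrolein
Product: 5 4-[(1S,6R)-4,6-dimethyl-5-oxocyclohex-3-en-1-yl]-4-methylpentanal
Conditions: Fe(acac)3 (30 mol%), PhSiH3, EtOH/ethylene glycol, 60 °C
Reagents that add atoms: none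
Why: Iron-hydride hydrogen-atom transfer to the 1,1-disubstituted isopropenyl alkene gives the tertiary C4 radical, which adds to acrolein (MHAT-initiated Giese-type reductive olefin coupling) and builds the quaternary C4 together with C3–C1; no stereocentre is formed and the electron-poor ring enone is a much slower hydrogen-atom acceptor.

Step 3
Reactants: 5 keto aldehyde
Product: 6 (5S,6R)-5-(5-hydroxy-2-methylpentan-2-yl)-2,6-dimethylcyclohex-2-en-1-one
Conditions: NaBH4 (0.3 equiv), MeOH/CH2Cl2, −78 °C
Reagents that add atoms: none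
Why: Borohydride reduces an aldehyde far faster than a conjugated ketone at −78 °C (chemoselective hydride reduction), so only C1 is reduced and no stereocentre is formed.

Step 4
Reactants: 6 hydroxy enone
Product: 7 (5S,6R)-5-(5-iodo-2-methylpentan-2-yl)-2,6-dimethylcyclohex-2-en-1-one
Conditions: PPh3, I2, imidazole, CH2Cl2, 0 °C
Reagents that add atoms: iodine [I][I]
Why: Appel-type iodination converts the primary alcohol into the iodide by SN2 displacement of the oxyphosphonium group without touching the enone.

Step 5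
Reactants: 7 iodo enone
Product: 9 (4aR,8aS)-2,5,5,8a-tetramethyl-4a,5,6,7,8,8a-hexahydronaphthalen-1(4H)-one (cis-fused; 5β-H and 10β-methyl), via lithium dienolate 8 (not isolated)
Conditions: LiN(iPr)2 (1.1 equiv), THF, −78 °C, 0.01 M; then DMPU, −78 → 0 °C
Reagents that add atoms: none
Why: LiN(iPr)2 removes the α′ proton at C10 under kinetic control to give the cross-conjugated dienolate 8, whose C10 terminus displaces the primary iodide at C1 in an intramolecular SN2 C-alkylation. The closest known reaction type is the intramolecular alkylation of cyclic ketone enolates used to make angularly methylated cis-fused bicyclic ketones. Ring A closes in the 6-(enolendo)-exo-tet mode. The new quaternary stereocentre C10 is controlled by C5: the tether is anchored through C4 on the adjacent ring carbon, so C1 can reach the enolate π lobe with collinear C10···C1–I geometry only on the face that carries C4, which places C1 cis to C4 and the methyl group on the β face. The step needs C-alkylation at C10 over O-alkylation, γ-deprotonation at C6 and intermolecular alkylation; these are secured by the kinetic amide base at −78 °C, the eight-membered ring that O-alkylation would require, the gem-dimethyl (Thorpe–Ingold) bias at C4 and high dilution. The cis ring fusion (5β-H) that results is intended and is corrected in step 7.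

Step 6
Reactants: 9 cis-fused bicyclic enone
Product: 10 (1R,4aR,8aS)-1-ethenyl-2,5,5,8a-tetramethyl-1,4,4a,5,6,7,8,8a-octahydronaphthalen-1-ol
Conditions: CH2=CHMgBr, CeCl3, THF, −78 → 0 °C
Reagents that add atoms: vinylmagnesium bromide C=C[Mg]Br
Why: Organocerium 1,2-addition to the hindered enone carbonyl at C9 suppresses conjugate addition; the new C9 carbinol centre should arise from attack on the convex face of the cis-fused bicycle but is lost in step 8.

Step 7
Reactants: 10 vinyl carbinol
Product: 12 (4R,4aS,8aS)-4-ethenyl-4-hydroxy-3,4a,8,8-tetramethyl-4a,5,6,7,8,8a-hexahydronaphthalen-1(4H)-one (trans-fused), via cis-fused hydroxy enone 11 (not isolated)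
Conditions: Rh2(cap)4 (dirhodium tetracaprolactamate, 1 mol%), t-BuOOH (70% aq.), K2CO3, CH2Cl2, rt; aqueous Na2SO3 wash; then NaOMe (cat.), MeOH, rt
Reagents that add atoms: tert-butyl hydroperoxide CC(C)(C)OO
Why: Peroxyl-radical hydrogen abstraction at the only secondary allylic position (C6) and collapse of the mixed peroxide give the enone (Rh2(cap)4/t-BuOOH allylic oxidation), and methoxide then equilibrates the now enolisable C5 to the trans ring fusion (5α-H), a thermodynamic epimerisation placed here because C9 is still sp3 and exerts no peri strain on C1.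

Step 8
Reactants: 12 trans-fused γ-hydroxy enone
Product: 13 (4aS,8aS)-4-ethenyl-3,4a,8,8-tetramethyl-4a,5,6,7,8,8a-hexahydronaphthalen-1(2H)-one
Conditions: SmI2 (2.5 equiv), THF/HMPA, −78 °C; then MeOH, −78 °C; pH 7 buffer
Reagents that add atoms: none
Why: Two single-electron transfers from SmI2 to the enone place negative charge on C8, hydroxide is expelled from the adjacent C9 (reductive elimination of a γ-hydroxy enone, the vinylogue of α-hydroxy ketone deoxygenation) and kinetic protonation of the extended enolate at C7 should give the β,γ-unsaturated ketone; no stereocentre is formed.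

Step 9
Reactants: 13 dienyl ketone
Product: 16 (2S,4aS,8aS)-4-ethenyl-3,4a,8,8-tetramethyl-2-(triethylsilyloxy)-4a,5,6,7,8,8a-hexahydronaphthalen-1(2H)-one, via potassium dienolate 14 (not isolated), via potassium alkoxide 15 (not isolated)
Conditions: KN(SiMe3)2 (1.0 equiv), THF, −78 °C; 2-(phenylsulfonyl)-3-phenyloxaziridine, −78 °C; then Et3SiCl, −78 → −20 °C
Reagents that add atoms: 2-(phenylsulfonyl)-3-phenyloxaziridine O=S(=O)(N1OC1c1ccccc1)c1ccccc1; chlorotriethylsilane CC[Si](Cl)(CC)CC
Why: The doubly activated C7 proton is removed selectively, the extended enolate is hydroxylated at its α carbon by the N-sulfonyloxaziridine (enolate α-hydroxylation) from the α face, that is axially and anti to the C10 and 4β methyl groups, and the alkoxide is silylated in the same flask before the α-ketol can isomerise, which sets C7 as 7α.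

Step 10
Reactants: 16 α-silyloxy ketone
Product: 17 (1S,2S,4aS,8aS)-4-ethenyl-3,4a,8,8-tetramethyl-2-(triethylsilyloxy)-1,2,4a,5,6,7,8,8a-octahydronaphthalen-1-ol
Conditions: NaBH4, CeCl3·7H2O, MeOH, −78 → −40 °C
Reagents that add atoms: none
Why: In this Luche-type reduction the β face of the C6 carbonyl is blocked by the syn-axial C10 and 4β methyl groups, so hydride should enter from the α face and give the axial 6β alcohol.

Step 11
Reactants: 17 6β-alcohol
Product: 18 (1S,2S,4aS,8aS)-4-ethenyl-3,4a,8,8-tetramethyl-2-(triethylsilyloxy)-1,2,4a,5,6,7,8,8a-octahydronaphthalen-1-yl acetate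
Conditions: Ac2O, DMAP, pyridine, 50 °C
Reagents that add atoms: acetic anhydride CC(=O)OC(C)=O
Why: DMAP-catalysed acylation of the hindered axial secondary alcohol (nucleophilic catalysis) touches no stereocentre, and the trans-diaxial silyl ether cannot migrate.

Step 12
Reactants: 19 but-2-yn-1-ol
Product: 21 (Z)-3-iodobut-2-en-1-ol, via sodium alkenylalanate 20 (not isolated)
Conditions: NaAlH2(OCH2CH2OCH3)2, THF, 0 °C → rt; then I2, −78 °C
Reagents that add atoms: iodine [I][I]
Why: Alkoxide-directed trans-hydroalumination of the propargylic alcohol places aluminium at C3 in a five-membered alanate, and iodinolysis with retention gives the Z-alkenyl iodide (hydroalumination–iodination), which fixes the later 13Z geometry.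

Step 13
Reactants: 18 diene acetate; 21 (Z)-3-iodobut-2-en-1-ol
Product: 23 (1S,2S,4aS,8aS)-4-[(3Z)-5-hydroxy-3-methylpent-3-en-1-yl]-3,4a,8,8-tetramethyl-2-(triethylsilyloxy)-1,2,4a,5,6,7,8,8a-octahydronaphthalen-1-yl acetate, via alkylborane 22 (not isolated)
Conditions: 9-borabicyclo[3.3.1]nonane (9-BBN), THF, rt; then 21, Pd(dppf)Cl2 (5 mol%), AsPh3, Cs2CO3, DMF/H2O, rt
Reagents that add atoms: none
Why: 9-BBN hydroborates the terminal vinyl group anti-Markovnikov (boron on C12) and leaves the tetrasubstituted C8=C9 bond alone, and the B-alkyl Suzuki–Miyaura coupling with the alkenyl iodide proceeds with retention of the Z geometry to complete the side chain.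

Step 14
Reactants: 23 silyl ether
Product: 24 (1S,2S,4aS,8aS)-2-hydroxy-4-[(3Z)-5-hydroxy-3-methylpent-3-en-1-yl]-3,4a,8,8-tetramethyl-1,2,4a,5,6,7,8,8a-octahydronaphthalen-1-yl acetate (CNP0183298.2)
Conditions: HF·pyridine, pyridine, THF, 0 °C
Reagents that add atoms: none
Why: Buffered fluoride cleavage of the secondary triethylsilyl ether (desilylation) frees the 7α-hydroxyl without acetyl migration, which the trans-diaxial arrangement of O6 and O7 disfavours.

Compound list
1 | (S)-(+)-carvone, (5S)-2-methyl-5-(prop-1-en-2-yl)cyclohex-2-en-1-one | C1C=C(C)C(=O)C[C@H]1C(C)=C | starting material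
2 | lithium α′-enolate of 1 | C1C=C(C)C([O-])=C[C@H]1C(C)=C.[Li+] | intermediate (not isolated)
3 | (5S,6R)-2,6-dimethyl-5-(prop-1-en-2-yl)cyclohex-2-en-1-one | C1C=C(C)C(=O)[C@H](C)[C@H]1C(C)=C | intermediate
4 | acrolein (prop-2-enal) | C=CC=O | starting material
5 | 4-[(1S,6R)-4,6-dimethyl-5-oxocyclohex-3-en-1-yl]-4-methylpentanal | C1C=C(C)C(=O)[C@H](C)[C@H]1C(C)(C)CCC=O | intermediate
6 | (5S,6R)-5-(5-hydroxy-2-methylpentan-2-yl)-2,6-dimethylcyclohex-2-en-1-one | C1C=C(C)C(=O)[C@H](C)[C@H]1C(C)(C)CCCO | intermediate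
7 | (5S,6R)-5-(5-iodo-2-methylpentan-2-yl)-2,6-dimethylcyclohex-2-en-1-one | C1C=C(C)C(=O)[C@H](C)[C@H]1C(C)(C)CCCI | intermediate
8 | lithium cross-conjugated dienolate of 7 (C9–O, C9=C10) | C1C=C(C)C([O-])=C(C)[C@H]1C(C)(C)CCCI.[Li+] | intermediate (not isolated)
9 | (4aR,8aS)-2,5,5,8a-tetramethyl-4a,5,6,7,8,8a-hexahydronaphthalen-1(4H)-one, cis-fused | C1C=C(C)C(=O)[C@@]2(C)CCCC(C)(C)[C@@H]12 | intermediate
10 | (1R,4aR,8aS)-1-ethenyl-2,5,5,8a-tetramethyl-1,4,4a,5,6,7,8,8a-octahydronaphthalen-1-ol | C1C=C(C)[C@](O)(C=C)[C@@]2(C)CCCC(C)(C)[C@@H]12 | intermediate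
11 | (4R,4aS,8aR)-4-ethenyl-4-hydroxy-3,4a,8,8-tetramethyl-4a,5,6,7,8,8a-hexahydronaphthalen-1(4H)-one, cis-fused | O=C1C=C(C)[C@](O)(C=C)[C@@]2(C)CCCC(C)(C)[C@@H]12 | intermediate (not isolated)
12 | (4R,4aS,8aS)-4-ethenyl-4-hydroxy-3,4a,8,8-tetramethyl-4a,5,6,7,8,8a-hexahydronaphthalen-1(4H)-one, trans-fused | O=C1C=C(C)[C@](O)(C=C)[C@@]2(C)CCCC(C)(C)[C@H]12 | intermediate
13 | (4aS,8aS)-4-ethenyl-3,4a,8,8-tetramethyl-4a,5,6,7,8,8a-hexahydronaphthalen-1(2H)-one | O=C1CC(C)=C(C=C)[C@@]2(C)CCCC(C)(C)[C@H]12 | intermediate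
14 | potassium extended enolate of 13 (C6–O, C6=C7) | [O-]C1=CC(C)=C(C=C)[C@@]2(C)CCCC(C)(C)[C@H]12.[K+] | intermediate (not isolated)
15 | potassium alkoxide of the 7α-hydroxy derivative of 13 | O=C1[C@@H]([O-])C(C)=C(C=C)[C@@]2(C)CCCC(C)(C)[C@H]12.[K+] | intermediate (not isolated)
16 | (2S,4aS,8aS)-4-ethenyl-3,4a,8,8-tetramethyl-2-(triethylsilyloxy)-4a,5,6,7,8,8a-hexahydronaphthalen-1(2H)-one | O=C1[C@@H](O[Si](CC)(CC)CC)C(C)=C(C=C)[C@@]2(C)CCCC(C)(C)[C@H]12 | intermediate
17 | (1S,2S,4aS,8aS)-4-ethenyl-3,4a,8,8-tetramethyl-2-(triethylsilyloxy)-1,2,4a,5,6,7,8,8a-octahydronaphthalen-1-ol | O[C@@H]1[C@@H](O[Si](CC)(CC)CC)C(C)=C(C=C)[C@@]2(C)CCCC(C)(C)[C@H]12 | intermediate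
18 | (1S,2S,4aS,8aS)-4-ethenyl-3,4a,8,8-tetramethyl-2-(triethylsilyloxy)-1,2,4a,5,6,7,8,8a-octahydronaphthalen-1-yl acetate | CC(=O)O[C@@H]1[C@@H](O[Si](CC)(CC)CC)C(C)=C(C=C)[C@@]2(C)CCCC(C)(C)[C@H]12 | intermediate
19 | but-2-yn-1-ol | CC#CCO | starting material
20 | sodium cyclic (Z)-alkenylalanate from 19 | [Na+].CC1=CCO[Al-]1(OCCOC)OCCOC | intermediate (not isolated)
21 | (Z)-3-iodobut-2-en-1-ol | I/C(C)=C\CO | intermediate
22 | B-alkyl-9-BBN adduct of 18 (boron on C12) | CC(=O)O[C@@H]1[C@@H](O[Si](CC)(CC)CC)C(C)=C(CCB3C4CCCC3CCC4)[C@@]2(C)CCCC(C)(C)[C@H]12 | intermediate (not isolated)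
23 | (1S,2S,4aS,8aS)-4-[(3Z)-5-hydroxy-3-methylpent-3-en-1-yl]-3,4a,8,8-tetramethyl-2-(triethylsilyloxy)-1,2,4a,5,6,7,8,8a-octahydronaphthalen-1-yl acetate | CC(=O)O[C@@H]1[C@@H](O[Si](CC)(CC)CC)C(C)=C(CC/C(C)=C\CO)[C@@]2(C)CCCC(C)(C)[C@H]12 | intermediate
24 | (1S,2S,4aS,8aS)-2-hydroxy-4-[(3Z)-5-hydroxy-3-methylpent-3-en-1-yl]-3,4a,8,8-tetramethyl-1,2,4a,5,6,7,8,8a-octahydronaphthalen-1-yl acetate (6β-acetoxy-7α-hydroxylabda-8,13Z-dien-15-ol) | CC(=O)O[C@@H]1[C@@H](O)C(C)=C(CC/C(C)=C\CO)[C@@]2(C)CCCC(C)(C)[C@H]12 | target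

Total step count: 14. Longest linear sequence: 13 (steps 1–11, 13 and 14).

Steps most likely to fail

Step 7. What may go wrong: hydrogen abstraction at the C17 methyl or ionisation of the bis-allylic tertiary carbinol instead of clean oxidation at C6, and an incomplete or unfavourable equilibration at C5. The fallback sets out from 9 and comes back at 13. The enone 9 itself is oxidised at C6 with Rh2(cap)4/t-BuOOH before any carbinol is present, and the ene-dione is equilibrated with NaOMe to the trans-fused ene-dione F5, a cis-to-trans isomerisation that is well documented for angularly methylated ene-diones. NaBH4/CeCl3 at −78 °C should then reduce only the unhindered C6 carbonyl from the α face to the 6β-hydroxy enone F6. Excess CH2=CHMgBr/CeCl3 should add to the C9 carbonyl to give the diol F7, and MnO2 should oxidise the secondary allylic alcohol to the hydroxy enone F8 (the C9 epimer of 12). The SmI2 conditions of step 8 should convert F8 into 13.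

Step 8. What may go wrong: conjugate reduction that keeps the hydroxyl, or protonation of the extended enolate at C9 or C12 that moves the double bonds into conjugation with the ketone. The fallback sets out from 12 and comes back at 13; it replaces the electron-transfer reduction by a redox-neutral conjugate elimination. NaBH4/CeCl3 should give the 6β,9α-diol F9, and Et3SiOTf/2,6-lutidine at −78 °C should silylate only the secondary hydroxyl to give the silyl ether F10. Methyl N-(triethylammoniumsulfonyl)carbamate should ionise the tertiary bis-allylic carbinol, and loss of the C6 proton should give the silyl dienol ether F11. Bu4NF buffered with AcOH at −78 °C should protonate C7 kinetically and return 13.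

Step 5. What may go wrong: insufficient facial discrimination when the bond is made to the fully substituted enolate carbon, γ-deprotonation at C6, or intermolecular alkylation. The fallback sets out from 1 and comes back at 9; the ring is closed onto a less substituted enolate and the quaternary centre is set afterwards by angular methylation. (S)-Carvone 1 is coupled with acrolein under the conditions of step 2 to give the aldehyde F1, which is reduced to the alcohol F2 and converted into the iodide F3 as in steps 3 and 4. LiN(iPr)2 should then close ring A to the cis-fused bicyclic enone F4. A second deprotonation at C10 followed by MeI, which should enter cis to H5 as is usual for angular methylation of such bicyclic enolates, should give 9.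

Further compounds
F1 | step 5 | 4-methyl-4-[(1S)-4-methyl-5-oxocyclohex-3-en-1-yl]pentanal | C1C=C(C)C(=O)C[C@H]1C(C)(C)CCC=O
F2 | step 5 | (5S)-5-(5-hydroxy-2-methylpentan-2-yl)-2-methylcyclohex-2-en-1-one | C1C=C(C)C(=O)C[C@H]1C(C)(C)CCCO
F3 | step 5 | (5S)-5-(5-iodo-2-methylpentan-2-yl)-2-methylcyclohex-2-en-1-one | C1C=C(C)C(=O)C[C@H]1C(C)(C)CCCI
F4 | step 5 | (4aS,8aS)-2,5,5-trimethyl-4a,5,6,7,8,8a-hexahydronaphthalen-1(4H)-one, cis-fused | C1C=C(C)C(=O)[C@H]2CCCC(C)(C)[C@@H]12
F5 | step 7 | (4aS,8aS)-2,5,5,8a-tetramethyl-4a,5,6,7,8,8a-hexahydronaphthalene-1,4-dione, trans-fused | O=C1C=C(C)C(=O)[C@@]2(C)CCCC(C)(C)[C@H]12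
F6 | step 7 | trans-fused 6β-hydroxy enone, 4-hydroxy-2,5,5,8a-tetramethyl-4a,5,6,7,8,8a-hexahydronaphthalen-1(4H)-one | O[C@@H]1C=C(C)C(=O)[C@@]2(C)CCCC(C)(C)[C@H]12
F7 | step 7 | trans-fused 6β,9β-dihydroxy-9α-vinyl diol, 1-ethenyl-2,5,5,8a-tetramethyl-1,4,4a,5,6,7,8,8a-octahydronaphthalene-1,4-diol | O[C@@H]1C=C(C)[C@@](O)(C=C)[C@@]2(C)CCCC(C)(C)[C@H]12
F8 | step 7 | C9 epimer of 12 (9β-hydroxy-9α-vinyl) | O=C1C=C(C)[C@@](O)(C=C)[C@@]2(C)CCCC(C)(C)[C@H]12
F9 | step 8 | trans-fused 6β,9α-dihydroxy-9β-vinyl diol | O[C@@H]1C=C(C)[C@](O)(C=C)[C@@]2(C)CCCC(C)(C)[C@H]12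
F10 | step 8 | 6β-triethylsilyl ether of F9 | CC[Si](CC)(CC)O[C@@H]1C=C(C)[C@](O)(C=C)[C@@]2(C)CCCC(C)(C)[C@H]12
F11 | step 8 | triethylsilyl dienol ether of 13 (C6–OSi, C6=C7, C8=C9) | CC[Si](CC)(CC)OC1=CC(C)=C(C=C)[C@@]2(C)CCCC(C)(C)[C@H]12
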